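**Retrosynthetic overview**
1. Target 25 ⇐ 8-O-acrylate 24 (last step: Morita–Baylis–Hillman hydroxymethylation) ⇐ diol 22 (C15 alcohol → enal, then 8-OH acylation).
2. Both rings of 22 are closed in one flask from open chain 18. First the ten-membered carbocycle forms through the C6–C7 bond, the C1→C10 closure of farnesyl diphosphate in germacrene biosynthesis; then the γ-lactone forms by O6→C12 acyl transfer, the costunolide-type lactonisation.
3. 18 ⇐ C7 aldehyde 15 + methyl acrylate (C11–C13). 15 ⇐ alkylidene lactone 11 (reduction gives 14-OH and 8-OH) ⇐ cross-metathesis of alkene 5 with α-methylene lactone 10 (sets C1=C10).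
4. 5 ⇐ crossed aldol condensation of hex-5-enal with glyoxal mono(dimethyl acetal) (sets C4=C5). C8 is bought in with (S)-5-(hydroxymethyl)butyrolactone; C6 and C7 are set in the ring closure relative to C8.

Assumption and conventions: the target is taken as drawn (6R,7R,8S); positions follow germacrane numbering (C1–C15, lactone C12–O–C6); in every macrocycle both ring alkenes are ring-cis (C2/C9 cis and C3/C6 cis, E,E by CIP) with H-6β, H-7α, H-8β; TBS = tert-butyldimethylsilyl, TES = triethylsilyl.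

**Step 1**
Reactants: 1 hex-5-enal; 2 2,2-dimethoxyacetaldehyde
Product: 4 (E)-2-(but-3-en-1-yl)-4,4-dimethoxybut-2-en-1-ol, via enal 3 (not isolated)
Conditions: 2 (60 % aq., 2.5 equiv), pyrrolidine (20 mol %), PhCO2H (20 mol %), i-PrOH, 50 °C; then MeOH, CeCl3·7H2O, NaBH4, 0 °C
Reagents that add atoms: none
Why: Amine-catalysed (Mannich-type) crossed aldol condensation of enolisable 1 with non-enolisable 2 gives the thermodynamic E-enal (CHO trans to the acetal carbon, which is the ring-cis C4=C5 geometry with C3 cis to C6), and Luche 1,2-reduction in the same flask turns C15 into the allylic alcohol.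

**Step 2**
Reactants: 4 (E)-2-(but-3-en-1-yl)-4,4-dimethoxybut-2-en-1-ol
Product: 5 (E)-2-(but-3-en-1-yl)-4,4-dimethoxybut-2-en-1-yl TBS ether
Conditions: TBSCl, imidazole, CH2Cl2, 23 °C
Reagents that add atoms: tert-butyldimethylsilyl chloride, CC(C)(C)[Si](C)(C)Cl
Why: Standard silylation masks 15-OH until the end while the C6 aldehyde stays latent as its dimethyl acetal.

**Step 3**
Reactants: 6 (S)-5-(hydroxymethyl)dihydrofuran-2(3H)-one
Product: 7 (S)-5-[(TES-oxy)methyl]dihydrofuran-2(3H)-one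
Conditions: TESCl, imidazole, CH2Cl2, 0 °C
Reagents that add atoms: chlorotriethylsilane, CC[Si](Cl)(CC)CC
Why: Silylation of the primary alcohol (future C7); the lactone carbinol carbon is C8 of the target and keeps its S configuration from this chiral-pool lactone through the whole route.

**Step 4**
Reactants: 7 (S)-5-[(TES-oxy)methyl]dihydrofuran-2(3H)-one
Product: 10 (S)-3-methylidene-5-[(TES-oxy)methyl]dihydrofuran-2(3H)-one, via Mannich base 8 (not isolated), via methiodide 9 (not isolated)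
Conditions: LDA, THF, −78 °C; Me2N=CH2+ I−, −78 → 23 °C; then MeI, 23 °C; then aq. NaHCO3, CH2Cl2
Reagents that add atoms: Eschenmoser's salt (N,N-dimethylmethyleneiminium iodide), C=[N+](C)C.[I-]
Why: Eschenmoser methylenation (Mannich reaction of the lactone enolate, N-methylation, β-elimination) installs the exocyclic alkene for metathesis without touching C8.

**Step 5**
Reactants: 5 (E)-2-(but-3-en-1-yl)-4,4-dimethoxybut-2-en-1-yl TBS ether; 10 (S)-3-methylidene-5-[(TES-oxy)methyl]dihydrofuran-2(3H)-one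
Product: 11 (3E,5S)-3-[(4E)-4-[(TBS-oxy)methyl]-6,6-dimethoxyhex-4-en-1-ylidene]-5-[(TES-oxy)methyl]dihydrofuran-2(3H)-one
Conditions: second-generation Hoveyda–Grubbs catalyst RuCl2(=CH-C6H4-2-O-i-Pr)(H2IMes) (H2IMes = 1,3-dimesitylimidazolidin-2-ylidene; 5 mol %), 2,6-dichloro-1,4-benzoquinone (10 mol %), 5 (2 equiv), CH2Cl2, 40 °C
Reagents that add atoms: none
Why: Olefin cross-metathesis of a terminal alkene with the α-methylene lactone gives the conjugated alkylidene lactone as the thermodynamic E isomer (C2 cis to ring CH2 C9), which fixes the ring-cis C1=C10 geometry; the benzoquinone suppresses Ru–H isomerisation to the endocyclic butenolide.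

**Step 6**
Reactants: 11 (3E,5S)-3-[(4E)-4-[(TBS-oxy)methyl]-6,6-dimethoxyhex-4-en-1-ylidene]-5-[(TES-oxy)methyl]dihydrofuran-2(3H)-one
Product: 12 (2S,4E,8E)-4-(hydroxymethyl)-8-[(TBS-oxy)methyl]-10,10-dimethoxy-1-(TES-oxy)deca-4,8-dien-2-ol
Conditions: i-Bu2AlH (4 equiv), CH2Cl2, −78 → 0 °C; aq. Rochelle salt
Reagents that add atoms: none
Why: DIBAL reduction of the lactone to the diol frees 14-OH (primary allylic) and 8-OH (secondary) with the alkene geometry retained.

**Step 7**
Reactants: 12 (2S,4E,8E)-4-(hydroxymethyl)-8-[(TBS-oxy)methyl]-10,10-dimethoxy-1-(TES-oxy)deca-4,8-dien-2-ol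
Product: 14 (2S,4E,8E)-4-(acetoxymethyl)-2-(TBS-oxy)-8-[(TBS-oxy)methyl]-10,10-dimethoxy-1-(TES-oxy)deca-4,8-diene, via monoacetate 13 (not isolated)
Conditions: AcCl (1.05 equiv), 2,4,6-collidine, CH2Cl2, −78 °C; then imidazole, TBSCl, DMF, 23 °C
Reagents that add atoms: acetyl chloride, CC(Cl)=O; tert-butyldimethylsilyl chloride, CC(C)(C)[Si](C)(C)Cl
Why: Kinetic acetylation of the primary allylic alcohol over the hindered secondary one installs the 14-OAc, then silylation protects 8-OH so that the later lactonisation can only involve O6.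

**Step 8**
Reactants: 14 (2S,4E,8E)-4-(acetoxymethyl)-2-(TBS-oxy)-8-[(TBS-oxy)methyl]-10,10-dimethoxy-1-(TES-oxy)deca-4,8-diene
Product: 15 (2S,4E,8E)-4-(acetoxymethyl)-2-(TBS-oxy)-8-[(TBS-oxy)methyl]-10,10-dimethoxydeca-4,8-dienal
Conditions: (COCl)2, DMSO, CH2Cl2, −78 → −30 °C; then Et3N, −78 → 0 °C
Reagents that add atoms: none
Why: Direct Swern oxidation of a primary triethylsilyl ether: the chlorosulfonium reagent cleaves the unhindered primary Et3Si–O bond and the alkoxysulfonium collapses to the C7 aldehyde, while the secondary and the TBS ethers survive and the cold, brief base contact keeps the α-silyloxy centre intact.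

**Step 9**
Reactants: 15 (2S,4E,8E)-4-(acetoxymethyl)-2-(TBS-oxy)-8-[(TBS-oxy)methyl]-10,10-dimethoxydeca-4,8-dienal; 16 methyl acrylate
Product: 17 methyl (4S,6E,10E)-6-(acetoxymethyl)-3-hydroxy-4-(TBS-oxy)-10-[(TBS-oxy)methyl]-12,12-dimethoxy-2-methylidenedodeca-6,10-dienoate (C3 epimers)
Conditions: 16 (10 equiv), DABCO (1 equiv), MeOH (2 equiv), 23 °C, 3–5 d
Reagents that add atoms: none
Why: Morita–Baylis–Hillman reaction of the activated α-silyloxy aldehyde brings in C11–C13 in one step; the new carbinol centre (C7) is irrelevant because it becomes sp2 in the next step.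

**Step 10**
Reactants: 17 methyl (4S,6E,10E)-6-(acetoxymethyl)-3-hydroxy-4-(TBS-oxy)-10-[(TBS-oxy)methyl]-12,12-dimethoxy-2-methylidenedodeca-6,10-dienoate
Product: 18 methyl (2Z,4S,6E,10E)-6-(acetoxymethyl)-2-(bromomethyl)-4-(TBS-oxy)-10-[(TBS-oxy)methyl]-12,12-dimethoxydodeca-2,6,10-trienoate
Conditions: NBS, Me2S, CH2Cl2, −20 → 23 °C
Reagents that add atoms: N-bromosuccinimide, O=C1CCC(=O)N1Br
Why: Corey–Kim-type activation of the allylic alcohol followed by SN2′ attack of bromide transposes the allylic system to the thermodynamic trisubstituted 2-(bromomethyl)enoate (ester trans to C8) under neutral conditions that spare the acetal.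

**Step 11**
Reactants: 18 methyl (2Z,4S,6E,10E)-6-(acetoxymethyl)-2-(bromomethyl)-4-(TBS-oxy)-10-[(TBS-oxy)methyl]-12,12-dimethoxydodeca-2,6,10-trienoate
Product: 21 14-acetoxy-8α,15-bis(TBS-oxy)germacra-1(10),4,11(13)-trien-12,6α-olide, via bromo enal 19 (not isolated), via hydroxy ester 20 (not isolated)
Conditions: In powder (3 equiv), THF/H2O/AcOH (8:2:1), 18 added by syringe pump over 10 h (final 2 mM), 35 °C; then p-TsOH·H2O (10 mol %), CH2Cl2, 23 °C
Reagents that add atoms: water, O
Why: Proposed new method: the mild aqueous acid unmasks the very labile α,β-unsaturated acetal to the C6 enal while In inserts into the allylic C–Br bond to give a water-tolerant allylindium, which attacks the enal carbonyl through its γ-carbon C7 (SE2′, cyclic transition state) and so closes the ten-membered ring at the bond that germacrene synthase forms, after which O6 lactonises onto C12 as in costunolide biosynthesis; C6 and C7 are set relative to the fixed C8 centre through the transition state that keeps O6, the C7 acrylate arm and the C8 silyl ether all pseudo-equatorial (7,8-trans and 6,7-trans, the trans-fused lactone), and the slow release of the aldehyde acts as extra dilution; the closest known reaction types are the aqueous In-mediated Barbier reaction of 2-(bromomethyl)acrylates with aldehydes (intramolecular to five- to seven-membered rings) and the CrCl2-mediated ten-membered closure of ω-formyl allylic bromides.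

**Step 12**
Reactants: 21 14-acetoxy-8α,15-bis(TBS-oxy)germacra-1(10),4,11(13)-trien-12,6α-olide
Product: 22 14-acetoxy-8α,15-dihydroxygermacra-1(10),4,11(13)-trien-12,6α-olide
Conditions: HF·pyridine, pyridine, THF, 0 → 23 °C
Reagents that add atoms: none
Why: Fluoride cleavage of both silyl ethers under buffered, non-basic conditions that avoid 12,6- to 12,8-translactonisation and leave the acetate and the α-methylene lactone alone.

**Step 13**
Reactants: 22 14-acetoxy-8α,15-dihydroxygermacra-1(10),4,11(13)-trien-12,6α-olide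
Product: 23 14-acetoxy-8α-hydroxy-15-oxogermacra-1(10),4,11(13)-trien-12,6α-olide
Conditions: MnO2 (20 equiv), CH2Cl2, 23 °C
Reagents that add atoms: none
Why: MnO2 oxidises only the allylic primary alcohol (8-OH is not allylic) to the enal, whose CHO-trans-to-C6 geometry is both the ring-cis one already present and the thermodynamic one.

**Step 14**
Reactants: 23 14-acetoxy-8α-hydroxy-15-oxogermacra-1(10),4,11(13)-trien-12,6α-olide
Product: 24 14-acetoxy-8α-(acryloyloxy)-15-oxogermacra-1(10),4,11(13)-trien-12,6α-olide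
Conditions: acryloyl chloride, Et3N, CH2Cl2, −20 → 0 °C
Reagents that add atoms: acryloyl chloride, C=CC(Cl)=O
Why: O-Acylation of the secondary 8α-hydroxyl proceeds with retention at C8.

**Step 15**
Reactants: 24 14-acetoxy-8α-(acryloyloxy)-15-oxogermacra-1(10),4,11(13)-trien-12,6α-olide
Product: 25 14-acetoxy-8α-[2-(hydroxymethyl)acryloyloxy]-15-oxogermacra-1(10),4,11(13)-trien-12,6α-olide (target)
Conditions: 37 % aq. HCHO (5 equiv), DABCO (1 equiv), 1,4-dioxane/H2O (1:1), 23 °C
Reagents that add atoms: formaldehyde, C=O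
Why: Morita–Baylis–Hillman reaction: DABCO can turn over only on the acceptor that has an α-hydrogen (the 8-O-acrylate; the α-methylene lactone and the enal are α-substituted), the ammonium enolate traps formaldehyde and β-elimination gives the free 2-(hydroxymethyl)acrylate without a protecting group.

**Compound list**
1 | hex-5-enal | C=CCCCC=O | starting material
2 | 2,2-dimethoxyacetaldehyde | COC(OC)C=O | starting material
3 | (E)-2-(but-3-en-1-yl)-4,4-dimethoxybut-2-enal | COC(OC)/C=C(C=O)\CCC=C | intermediate (not isolated)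
4 | (E)-2-(but-3-en-1-yl)-4,4-dimethoxybut-2-en-1-ol | COC(OC)/C=C(CO)\CCC=C | intermediate
5 | tert-butyl{[(2E)-2-(but-3-en-1-yl)-4,4-dimethoxybut-2-en-1-yl]oxy}dimethylsilane | COC(OC)/C=C(CO[Si](C)(C)C(C)(C)C)\CCC=C | intermediate
6 | (S)-5-(hydroxymethyl)dihydrofuran-2(3H)-one | O=C1CC[C@@H](CO)O1 | starting material
7 | (S)-5-{[(triethylsilyl)oxy]methyl}dihydrofuran-2(3H)-one | O=C1CC[C@@H](CO[Si](CC)(CC)CC)O1 | intermediate
8 | (5S)-3-[(dimethylamino)methyl]-5-{[(triethylsilyl)oxy]methyl}dihydrofuran-2(3H)-one (C3 epimers) | CN(C)CC1C[C@@H](CO[Si](CC)(CC)CC)OC1=O | intermediate (not isolated)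
9 | N,N,N-trimethyl-1-[(5S)-2-oxo-5-{[(triethylsilyl)oxy]methyl}tetrahydrofuran-3-yl]methanaminium iodide | C[N+](C)(C)CC1C[C@@H](CO[Si](CC)(CC)CC)OC1=O.[I-] | intermediate (not isolated)
10 | (S)-3-methylidene-5-{[(triethylsilyl)oxy]methyl}dihydrofuran-2(3H)-one | C=C1C[C@@H](CO[Si](CC)(CC)CC)OC1=O | intermediate
11 | (3E,5S)-3-[(4E)-4-{[(tert-butyldimethylsilyl)oxy]methyl}-6,6-dimethoxyhex-4-en-1-ylidene]-5-{[(triethylsilyl)oxy]methyl}dihydrofuran-2(3H)-one | COC(OC)/C=C(CO[Si](C)(C)C(C)(C)C)\CC/C=C1\C[C@@H](CO[Si](CC)(CC)CC)OC1=O | intermediate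
12 | (2S,4E,8E)-8-{[(tert-butyldimethylsilyl)oxy]methyl}-4-(hydroxymethyl)-10,10-dimethoxy-1-[(triethylsilyl)oxy]deca-4,8-dien-2-ol | COC(OC)/C=C(CO[Si](C)(C)C(C)(C)C)\CC/C=C(CO)\C[C@H](O)CO[Si](CC)(CC)CC | intermediate
13 | (2S,4E,8E)-4-(acetoxymethyl)-8-{[(tert-butyldimethylsilyl)oxy]methyl}-10,10-dimethoxy-1-[(triethylsilyl)oxy]deca-4,8-dien-2-ol | COC(OC)/C=C(CO[Si](C)(C)C(C)(C)C)\CC/C=C(COC(C)=O)\C[C@H](O)CO[Si](CC)(CC)CC | intermediate (not isolated)
14 | (2S,4E,8E)-4-(acetoxymethyl)-2-[(tert-butyldimethylsilyl)oxy]-8-{[(tert-butyldimethylsilyl)oxy]methyl}-10,10-dimethoxy-1-[(triethylsilyl)oxy]deca-4,8-diene | COC(OC)/C=C(CO[Si](C)(C)C(C)(C)C)\CC/C=C(COC(C)=O)\C[C@H](O[Si](C)(C)C(C)(C)C)CO[Si](CC)(CC)CC | intermediate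
15 | (2S,4E,8E)-4-(acetoxymethyl)-2-[(tert-butyldimethylsilyl)oxy]-8-{[(tert-butyldimethylsilyl)oxy]methyl}-10,10-dimethoxydeca-4,8-dienal | COC(OC)/C=C(CO[Si](C)(C)C(C)(C)C)\CC/C=C(COC(C)=O)\C[C@H](O[Si](C)(C)C(C)(C)C)C=O | intermediate
16 | methyl acrylate | C=CC(=O)OC | starting material
17 | methyl (4S,6E,10E)-6-(acetoxymethyl)-4-[(tert-butyldimethylsilyl)oxy]-10-{[(tert-butyldimethylsilyl)oxy]methyl}-3-hydroxy-12,12-dimethoxy-2-methylidenedodeca-6,10-dienoate (C3 epimers) | COC(OC)/C=C(CO[Si](C)(C)C(C)(C)C)\CC/C=C(COC(C)=O)\C[C@H](O[Si](C)(C)C(C)(C)C)C(O)C(=C)C(=O)OC | intermediate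
18 | methyl (2Z,4S,6E,10E)-6-(acetoxymethyl)-2-(bromomethyl)-4-[(tert-butyldimethylsilyl)oxy]-10-{[(tert-butyldimethylsilyl)oxy]methyl}-12,12-dimethoxydodeca-2,6,10-trienoate | COC(OC)/C=C(CO[Si](C)(C)C(C)(C)C)\CC/C=C(COC(C)=O)\C[C@H](O[Si](C)(C)C(C)(C)C)/C=C(\CBr)C(=O)OC | intermediate
19 | methyl (2Z,4S,6E,10E)-6-(acetoxymethyl)-2-(bromomethyl)-4-[(tert-butyldimethylsilyl)oxy]-10-{[(tert-butyldimethylsilyl)oxy]methyl}-12-oxododeca-2,6,10-trienoate | O=C/C=C(CO[Si](C)(C)C(C)(C)C)\CC/C=C(COC(C)=O)\C[C@H](O[Si](C)(C)C(C)(C)C)/C=C(\CBr)C(=O)OC | intermediate (not isolated)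
20 | methyl 14-acetoxy-8α,15-bis[(tert-butyldimethylsilyl)oxy]-6α-hydroxygermacra-1(10),4,11(13)-trien-12-oate (ring-cis alkenes; H-6β, H-7α, H-8β) | CC(C)(C)[Si](C)(C)O[C@H]1C/C(COC(C)=O)=C\CC/C(CO[Si](C)(C)C(C)(C)C)=C\[C@@H](O)[C@@H]1C(=C)C(=O)OC | intermediate (not isolated)
21 | 14-acetoxy-8α,15-bis[(tert-butyldimethylsilyl)oxy]germacra-1(10),4,11(13)-trien-12,6α-olide (ring-cis alkenes; trans-fused lactone) | CC(C)(C)[Si](C)(C)O[C@H]1C/C(COC(C)=O)=C\CC/C(CO[Si](C)(C)C(C)(C)C)=C\[C@H]2OC(=O)C(=C)[C@H]12 | intermediate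
22 | 14-acetoxy-8α,15-dihydroxygermacra-1(10),4,11(13)-trien-12,6α-olide | O[C@H]1C/C(COC(C)=O)=C\CC/C(CO)=C\[C@H]2OC(=O)C(=C)[C@H]12 | intermediate
23 | 14-acetoxy-8α-hydroxy-15-oxogermacra-1(10),4,11(13)-trien-12,6α-olide | O[C@H]1C/C(COC(C)=O)=C\CC/C(C=O)=C\[C@H]2OC(=O)C(=C)[C@H]12 | intermediate
24 | 14-acetoxy-8α-(acryloyloxy)-15-oxogermacra-1(10),4,11(13)-trien-12,6α-olide | C=CC(=O)O[C@H]1C/C(COC(C)=O)=C\CC/C(C=O)=C\[C@H]2OC(=O)C(=C)[C@H]12 | intermediate
25 | 14-acetoxy-8α-[2-(hydroxymethyl)acryloyloxy]-15-oxogermacra-1(10),4,11(13)-trien-12,6α-olide (CNP0198933.2) | C=C(CO)C(=O)O[C@H]1C/C(COC(C)=O)=C\CC/C(C=O)=C\[C@H]2OC(=O)C(=C)[C@H]12 | target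

**Step count and risks**
Total step count: 15. Longest linear sequence: 13 steps (1, 2, 5–15; the branch 3, 4, 5–15 is equally long).

The three steps most likely to fail:

Step 11 (ring closure). A ten-membered ring with two cis alkenes must close faster than the allylindium is protonated by water, and the C6/C7 configuration rests on macrocyclic control. The fallback sets out from 18 and comes back at 21. It gives up the one-flask aqueous organoindium cascade for a two-stage, anhydrous organochromium closure. The acetal alone is hydrolysed (PPTS, acetone/H2O, 0 °C) and bromo enal 19 is isolated. It is then added by syringe pump to CrCl2 (divalent chromium, 8 equiv) in THF at 23 °C (Nozaki–Hiyama–Kishi closure through a σ-allylchromium that cannot be protonated). Hydroxy ester 20 is lactonised with PPTS to 21. No new compound is made.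

Step 5 (cross-metathesis). Forming a trisubstituted alkylidene lactone by metathesis may give low turnover, E/Z mixtures or the endocyclic butenolide. The fallback sets out from 5 and 7 and comes back at 11; it replaces metathesis by a Horner–Wadsworth–Emmons olefination. Lemieux–Johnson cleavage of the terminal alkene of 5 (OsO4 cat., NaIO4, 2,6-lutidine, dioxane/H2O) gives (E)-4-{[(tert-butyldimethylsilyl)oxy]methyl}-6,6-dimethoxyhex-4-enal F1. Lactone 7 is O-phosphorylated (LDA, ClP(O)(OEt)2, THF, −78 °C) to the enol phosphate diethyl (5S)-5-{[(triethylsilyl)oxy]methyl}-4,5-dihydrofuran-2-yl phosphate F2. More LDA rearranges this in the same flask to diethyl [(5S)-2-oxo-5-{[(triethylsilyl)oxy]methyl}tetrahydrofuran-3-yl]phosphonate F3. Olefination of F1 with F3 (NaH, THF, 0 °C) gives the E-alkylidene lactone 11.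

Step 15 (final hydroxymethylation). The substrate carries three Michael acceptors, an acetate and a lactone in aqueous amine, so Rauhut–Currier coupling or hydrolysis may compete. The fallback sets out from 23 and comes back at 25; it brings in the complete side chain as a protected acid instead of building it on the molecule. Commercial ethyl 2-(hydroxymethyl)acrylate is silylated (TBSCl, imidazole) to ethyl 2-{[(tert-butyldimethylsilyl)oxy]methyl}acrylate F4. This is saponified (LiOH, THF/H2O, 0 °C) to 2-{[(tert-butyldimethylsilyl)oxy]methyl}acrylic acid F5. Steglich coupling with 23 (DCC, DMAP, CH2Cl2) gives 14-acetoxy-8α-[2-{[(tert-butyldimethylsilyl)oxy]methyl}acryloyloxy]-15-oxogermacra-1(10),4,11(13)-trien-12,6α-olide F6. Desilylation with HF·pyridine gives 25.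

**Further compounds**
F1 | step 5 | (E)-4-{[(tert-butyldimethylsilyl)oxy]methyl}-6,6-dimethoxyhex-4-enal | COC(OC)/C=C(CO[Si](C)(C)C(C)(C)C)\CCC=O
F2 | step 5 | diethyl (5S)-5-{[(triethylsilyl)oxy]methyl}-4,5-dihydrofuran-2-yl phosphate | CCOP(=O)(OCC)OC1=CC[C@@H](CO[Si](CC)(CC)CC)O1
F3 | step 5 | diethyl [(5S)-2-oxo-5-{[(triethylsilyl)oxy]methyl}tetrahydrofuran-3-yl]phosphonate (C3 epimers) | CCOP(=O)(OCC)C1C[C@@H](CO[Si](CC)(CC)CC)OC1=O
F0 | step 11 | none | none
F4 | step 15 | ethyl 2-{[(tert-butyldimethylsilyl)oxy]methyl}acrylate | CCOC(=O)C(=C)CO[Si](C)(C)C(C)(C)C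
F5 | step 15 | 2-{[(tert-butyldimethylsilyl)oxy]methyl}acrylic acid | OC(=O)C(=C)CO[Si](C)(C)C(C)(C)C
F6 | step 15 | 14-acetoxy-8α-[2-{[(tert-butyldimethylsilyl)oxy]methyl}acryloyloxy]-15-oxogermacra-1(10),4,11(13)-trien-12,6α-olide | C=C(CO[Si](C)(C)C(C)(C)C)C(=O)O[C@H]1C/C(COC(C)=O)=C\CC/C(C=O)=C\[C@H]2OC(=O)C(=C)[C@H]12
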